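**Retrosynthetic overview**

1. The target is numbered as a 7-oxabicyclo[4.1.0]hept-3-en-2-one: C1 quaternary oxirane carbon, C2 ketone, C3 heptenyl carbon, C4 CH2OH carbon, C5 carbinol, C6 oxirane CH. The end game is acidolysis of a tert-butyl ester and an acetonide, a Suzuki coupling at C3 of an α-iodo enone, and a cross-metathesis that turns a C1-allyl group into the enoate side chain.
2. Enabling feature: C4 with its CH2OH and C5 with its OH are a dihydroxyacetone unit hidden at the alkene oxidation level. Its neighbours are C3, which lies α to the C2 ketone, and C6, whose oxirane oxygen sits β to C4.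
3. The ring bonds C5–C6 (anti-aldol of the dihydroxyacetone α-carbon with an aldehyde) and C3=C4 (Horner–Wadsworth–Emmons olefination of the dihydroxyacetone ketone by a C3 phosphonate) are therefore made in one pot. The partners are dihydroxyacetone acetonide and a four-carbon chloro keto aldehyde (C6–C1–C2–C3); the aldol oxygen then closes the oxirane on the tertiary chloride at C1.
4. Ring order: the 1,3-dioxane (bought, temporary) comes first, the cyclohexenone and the oxirane both form in the key step, and the dioxane is opened in the last step. Phosphonate, chloride and acetonide are activating or temporary elements and are all lost on the way.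
5. The chloro keto aldehyde comes from ethyl 4-(diethoxyphosphoryl)-3-oxobutanoate by C-allylation, copper-catalysed enantioselective chlorination (which sets the C1 precursor centre) and reduction/oxidation.

Key step: step 5

Remark: ethyl 4-(diethoxyphosphoryl)-3-oxobutanoate is taken as a catalogue reagent (the phosphonate derived from ethyl 4-chloroacetoacetate).

**Route**

Step 1
Reactants: 1 ethyl 4-(diethoxyphosphoryl)-3-oxobutanoate; 2 allyl bromide
Product: 3 ethyl 2-[2-(diethoxyphosphoryl)acetyl]pent-4-enoate (racemic)
Conditions: NaH (1.0 equiv), THF, 0 °C; then 2 (1.0 equiv), 0 °C → rt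
Reagents that add atoms: none
Why: Acetoacetic-ester-type C-alkylation, in which one equivalent of NaH removes only the proton between ketone and ester (more acidic than the CH2 next to phosphorus) and the sodium enolate is allylated at carbon; the new stereocentre is racemic and is re-formed in step 2.

Step 2
Reactants: 3
Product: 4 ethyl (2R)-2-chloro-2-[2-(diethoxyphosphoryl)acetyl]pent-4-enoate
Conditions: Cu(OTf)2 (10 mol %), chiral spiro pyridyl-oxazoline ligand (12 mol %, enantiomer chosen for the 2R product), N-chlorosuccinimide (1.2 equiv), 4 Å MS, toluene, 0 °C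
Reagents that add atoms: N-chlorosuccinimide, O=C1CCC(=O)N1Cl
Why: Enantioselective electrophilic α-chlorination of a 2-substituted β-keto ester, in which the keto ester binds divalent copper as a bidentate enolate, the chiral ligand blocks one enolate face and N-chlorosuccinimide chlorinates the other to set the quaternary C–Cl centre (2R), while the less acidic CH2 next to phosphorus should stay untouched.

Step 3
Reactants: 4
Product: 5 diethyl [(3S)-3-chloro-2-hydroxy-3-(hydroxymethyl)hex-5-en-1-yl]phosphonate (both C2 epimers)
Conditions: iBu2AlH (4.5 equiv), CH2Cl2, −78 → −40 °C; aq. potassium sodium tartrate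
Reagents that add atoms: none
Why: Aluminium hydride reduction of ester and ketone, in which the covalent aluminium alkoxides should not displace the adjacent tertiary chloride at low temperature, the phosphonate ester is inert, and the new carbinol centre (both epimers) is erased in step 4.

Step 4
Reactants: 5
Product: 6 diethyl [(3S)-3-chloro-3-formyl-2-oxohex-5-en-1-yl]phosphonate
Conditions: Dess–Martin periodinane (2.6 equiv), CH2Cl2, 0 °C → rt; used without storage
Reagents that add atoms: none
Why: Dess–Martin oxidation of the primary and the secondary alcohol under neutral conditions should give the non-enolisable chloro keto aldehyde without touching the alkene, and the quaternary C–Cl centre has no α-hydrogen and cannot epimerise.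

Step 5
Reactants: 6; 7 2,2-dimethyl-1,3-dioxan-5-one
Product: 10 epoxy enone acetonide (7R,8R,8aR)-7,8-epoxy-2,2-dimethyl-7-(prop-2-en-1-yl)-7,8-dihydro-4H-1,3-benzodioxin-6(8aH)-one, via aldol chlorohydrin 8 (not isolated), via bicyclic chlorohydrin enone 9 (not isolated)
Conditions: 7 (1.5 equiv), L-proline (30 mol %), DMF, 4 °C; then Cs2CO3 (3 equiv), 0 °C → rt, same flask
Reagents that add atoms: none
Why: The enamine formed from 7 and L-proline adds through its carboxylic-acid-hydrogen-bonded chair transition state to the re face of the non-enolisable, chlorine-activated aldehyde of 6 and should give the anti aldol 8 (closest known type: amine-catalysed direct aldol of this dioxanone with α-chloro and other α-branched aldehydes). Cs2CO3 then removes the most acidic proton, the one between the ketone and phosphorus, and the carbanion condenses with the dioxanone carbonyl in an intramolecular Horner–Wadsworth–Emmons reaction (closest known type: ketophosphonate cyclisations to oxygenated cyclohexenones), so the carbocycle closes by 6-exo-trig addition to C=O followed by syn loss of diethyl phosphate to give 9. The oxirane closes by 3-exo-tet attack of the C8 alkoxide on the trans-disposed tertiary α-keto chloride with inversion, exactly the second stage of a Darzens condensation. C8a and C8 of 10 are set by the catalyst (anti, both R), and C7 comes from the (S)-chloride of 6 by stereospecific inversion (7R). The step needs the phosphonate carbanion to form and to cyclise in preference to the other enolisable positions and to intermolecular olefination of surplus 7, which its higher acidity and the six-membered transition state should secure. Because only the diastereomer with hydroxyl and chlorine trans on the new ring can close the oxirane, material derived from the minor enantiomer of 6 cannot finish the sequence, so 10 should be enantiomerically purer than 6.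

Step 6
Reactants: 10; 11 tert-butyl methacrylate
Product: 12 tert-butyl (2E)-4-[(7R,8R,8aR)-7,8-epoxy-2,2-dimethyl-6-oxo-6,7,8,8a-tetrahydro-4H-1,3-benzodioxin-7-yl]-2-methylbut-2-enoate
Conditions: second-generation Hoveyda–Grubbs catalyst (5 mol %), 11 (10 equiv), CH2Cl2, 40 °C
Reagents that add atoms: none
Why: Olefin cross-metathesis of the monosubstituted alkene with an excess of the slowly homodimerising 1,1-disubstituted acrylate, in which the trisubstituted, electron-poor ring enone stays out and the new trisubstituted enoate should form as the E isomer (ester trans to the chain, the usual outcome with methacrylates).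

Step 7
Reactants: 12
Product: 13 tert-butyl (2E)-4-[(7R,8R,8aR)-7,8-epoxy-5-iodo-2,2-dimethyl-6-oxo-6,7,8,8a-tetrahydro-4H-1,3-benzodioxin-7-yl]-2-methylbut-2-enoate
Conditions: I2 (2.5 equiv), pyridine/CH2Cl2 (1:1), DMAP (0.2 equiv), 0 °C → rt; aq. Na2S2O3
Reagents that add atoms: iodine, II
Why: Nucleophile-catalysed α-iodination of an enone (conjugate addition of pyridine or DMAP, iodination of the enolate, E1cB loss of the amine), which should place iodine at C5, the only enone α-C–H, without touching the α-methyl enoate or the epoxide.

Step 8
Reactants: 13; 14 (E)-hept-1-en-1-ylboronic acid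
Product: 15 tert-butyl (2E)-4-[(7R,8R,8aR)-7,8-epoxy-5-[(1E)-hept-1-en-1-yl]-2,2-dimethyl-6-oxo-6,7,8,8a-tetrahydro-4H-1,3-benzodioxin-7-yl]-2-methylbut-2-enoate
Conditions: Pd(PhCN)2Cl2 (5 mol %), AsPh3 (10 mol %), Ag2O (1.6 equiv), THF/H2O (8:1), rt
Reagents that add atoms: none
Why: Suzuki–Miyaura coupling, in which zerovalent palladium inserts into the electron-poor C–I bond at room temperature and Ag2O promotes transmetallation without a strong base, so the base-sensitive epoxy enone should survive and the E geometry of the boronic acid is transferred with retention.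

Step 9
Reactants: 15
Product: 16 (2E)-4-[(1R,5R,6R)-3-[(1E)-hept-1-en-1-yl]-5-hydroxy-4-(hydroxymethyl)-2-oxo-7-oxabicyclo[4.1.0]hept-3-en-1-yl]-2-methylbut-2-enoic acid (target)
Conditions: CF3CO2H/CH2Cl2/H2O (25:70:5), 0 °C → rt
Reagents that add atoms: none
Why: Acidolysis, in which the tert-butyl ester is cleaved through the tert-butyl cation and the isopropylidene acetal is hydrolysed, while the α,β-epoxy ketone, deactivated toward acid-promoted opening by the adjacent carbonyl, and the three stereocentres should remain untouched.

**Compound list**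

1 | ethyl 4-(diethoxyphosphoryl)-3-oxobutanoate | CCOC(=O)CC(=O)CP(=O)(OCC)OCC | starting material
2 | allyl bromide (3-bromoprop-1-ene) | C=CCBr | starting material
3 | ethyl 2-[2-(diethoxyphosphoryl)acetyl]pent-4-enoate (racemic) | CCOC(=O)C(CC=C)C(=O)CP(=O)(OCC)OCC | intermediate
4 | ethyl (2R)-2-chloro-2-[2-(diethoxyphosphoryl)acetyl]pent-4-enoate | CCOC(=O)[C@@](Cl)(CC=C)C(=O)CP(=O)(OCC)OCC | intermediate
5 | diethyl [(3S)-3-chloro-2-hydroxy-3-(hydroxymethyl)hex-5-en-1-yl]phosphonate (both C2 epimers) | OC[C@@](Cl)(CC=C)C(O)CP(=O)(OCC)OCC | intermediate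
6 | diethyl [(3S)-3-chloro-3-formyl-2-oxohex-5-en-1-yl]phosphonate | O=C[C@@](Cl)(CC=C)C(=O)CP(=O)(OCC)OCC | intermediate
7 | 2,2-dimethyl-1,3-dioxan-5-one | CC1(C)OCC(=O)CO1 | starting material
8 | diethyl {(3S,4R)-3-chloro-4-[(4S)-2,2-dimethyl-5-oxo-1,3-dioxan-4-yl]-4-hydroxy-2-oxo-3-(prop-2-en-1-yl)butyl}phosphonate (aldol chlorohydrin) | C=CC[C@@](Cl)(C(=O)CP(=O)(OCC)OCC)[C@H](O)[C@@H]1OC(C)(C)OCC1=O | intermediate
9 | (7S,8R,8aR)-7-chloro-8-hydroxy-2,2-dimethyl-7-(prop-2-en-1-yl)-7,8-dihydro-4H-1,3-benzodioxin-6(8aH)-one (bicyclic chlorohydrin enone) | O=C1C=C2COC(C)(C)O[C@H]2[C@@H](O)[C@@]1(Cl)CC=C | intermediate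
10 | (7R,8R,8aR)-7,8-epoxy-2,2-dimethyl-7-(prop-2-en-1-yl)-7,8-dihydro-4H-1,3-benzodioxin-6(8aH)-one (epoxy enone acetonide) | O=C1C=C2COC(C)(C)O[C@H]2[C@H]3O[C@@]13CC=C | intermediate
11 | tert-butyl methacrylate (tert-butyl 2-methylprop-2-enoate) | CC(=C)C(=O)OC(C)(C)C | starting material
12 | tert-butyl (2E)-4-[(7R,8R,8aR)-7,8-epoxy-2,2-dimethyl-6-oxo-6,7,8,8a-tetrahydro-4H-1,3-benzodioxin-7-yl]-2-methylbut-2-enoate | O=C1C=C2COC(C)(C)O[C@H]2[C@H]3O[C@@]13C/C=C(\C)C(=O)OC(C)(C)C | intermediate
13 | tert-butyl (2E)-4-[(7R,8R,8aR)-7,8-epoxy-5-iodo-2,2-dimethyl-6-oxo-6,7,8,8a-tetrahydro-4H-1,3-benzodioxin-7-yl]-2-methylbut-2-enoate | O=C1C(I)=C2COC(C)(C)O[C@H]2[C@H]3O[C@@]13C/C=C(\C)C(=O)OC(C)(C)C | intermediate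
14 | (E)-hept-1-en-1-ylboronic acid | CCCCC/C=C/B(O)O | starting material
15 | tert-butyl (2E)-4-[(7R,8R,8aR)-7,8-epoxy-5-[(1E)-hept-1-en-1-yl]-2,2-dimethyl-6-oxo-6,7,8,8a-tetrahydro-4H-1,3-benzodioxin-7-yl]-2-methylbut-2-enoate | O=C1C(/C=C/CCCCC)=C2COC(C)(C)O[C@H]2[C@H]3O[C@@]13C/C=C(\C)C(=O)OC(C)(C)C | intermediate
16 | (2E)-4-[(1R,5R,6R)-3-[(1E)-hept-1-en-1-yl]-5-hydroxy-4-(hydroxymethyl)-2-oxo-7-oxabicyclo[4.1.0]hept-3-en-1-yl]-2-methylbut-2-enoic acid | CCCCC/C=C/C1=C(CO)[C@@H](O)[C@H]2O[C@@]2(C/C=C(\C)C(=O)O)C1=O | target

**Step count and risks**

Total steps: 9. Longest linear sequence: 9 (1 → 16).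

Steps most likely to fail:

1. Step 5. The amine may attack the very electrophilic aldehyde of 6 and cleave off the formyl group, or the phosphonate of one molecule may condense with the aldehyde of another. Once base is added, the aldol may also lose water or revert before the ring closes. The fallback sets out from 6 and 7 and returns at 10. Ketone 7 is enolised with (c-C6H11)2BCl/Et3N (Et2O, −78 °C) to the boron enolate 5-[(dicyclohexylboranyl)oxy]-2,2-dimethyl-4H-1,3-dioxine F1. F1 adds to 6 at −78 °C through a closed chair transition state that again gives the anti relationship of the two new centres. After neutral work-up (pH 7 buffer, MeOH) chlorohydrin 8 is isolated and cyclised in a second flask with Cs2CO3 in DMF by way of 9 to 10. No amine is present in this variant, and the aldol and the ring closure are decoupled. Facial control relative to the chloride-bearing centre is then substrate-based. Because only the diastereomer 8 can reach the trans chlorohydrin 9, 10 should still emerge as the same enantiomer, with the enantiopurity of 6.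

2. Step 2. The copper–ligand complex may discriminate poorly between the faces of an acyclic, freely rotating keto ester enolate, or chlorination may compete at the CH2 next to phosphorus. The fallback sets out from 3 and returns at 4. The sodium enolate of 3 (NaH, THF, 0 °C) is chlorinated with N-chlorosuccinimide at the keto ester carbon to give racemic ethyl 2-chloro-2-[2-(diethoxyphosphoryl)acetyl]pent-4-enoate F2. Its enantiomers are separated by preparative supercritical-fluid chromatography on a chiral stationary phase to supply 4.

3. Step 6. Productive metathesis with the hindered acrylate may be slower than homodimerisation of 10 and decay of the catalyst. The fallback sets out from 10 and returns at 12. Ozonolysis of the terminal alkene only (O3, CH2Cl2/MeOH, −78 °C, stopped at the first indicator colour change; Me2S) should give [(7R,8R,8aR)-7,8-epoxy-2,2-dimethyl-6-oxo-6,7,8,8a-tetrahydro-4H-1,3-benzodioxin-7-yl]acetaldehyde F3; the conjugated ring enone reacts far more slowly with ozone. Wittig olefination of F3 with the stabilised ylide tert-butyl 2-(triphenylphosphoranylidene)propanoate (CH2Cl2, rt) should then give 12 as the E enoate.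

Further compounds
F1 | step 5 | 5-[(dicyclohexylboranyl)oxy]-2,2-dimethyl-4H-1,3-dioxine | CC1(C)OCC(OB(C2CCCCC2)C2CCCCC2)=CO1
F2 | step 2 | racemic ethyl 2-chloro-2-[2-(diethoxyphosphoryl)acetyl]pent-4-enoate | CCOC(=O)C(Cl)(CC=C)C(=O)CP(=O)(OCC)OCC
F3 | step 6 | [(7R,8R,8aR)-7,8-epoxy-2,2-dimethyl-6-oxo-6,7,8,8a-tetrahydro-4H-1,3-benzodioxin-7-yl]acetaldehyde | O=C1C=C2COC(C)(C)O[C@H]2[C@H]3O[C@@]13CC=O
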